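## The problem

Flavan numbering is used for rings A and C (O1, C2–C4, C4a–C8a), primes for ring B, and double primes for ring D (O4'–C2''–C3''–C4''–C5').

- The target is a (2S)-5,7-dihydroxyflavanone. Its ring B carries five contiguous substituents: C1' is bonded to C2, C2' bears a prenyl group, C3' a free hydroxyl, and O4'/C5' are closed into ring D, a (3''S)-2,2-dimethylchroman-3-ol. Only C6' is unsubstituted.
- Each of the two carbon substituents on ring B (prenyl at C2', the ring D methylene at C5') is ortho to one of the two catechol oxygens. The substitution pattern can therefore be dictated from those oxygens, provided the order of events is right.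
- The stereocentres C2 and C3'' are five bonds apart across the flat ring B. Neither can direct the other, so each needs its own reagent or catalyst control.
- C2 is fragile at the flavanone stage: base opens the β-aryloxy ketone by retro-oxa-Michael reaction to the chalcone, helped by the para-oxygen O4', and reclosure scrambles C2.
- The prenyl alkene excludes hydrogenolysis, cyclises onto O3' under strong acid, and competes in alkene oxidations. The oxygen at C3'' must therefore be introduced before the prenyl group exists. Ring A, once unmasked, is a nucleophilic and oxidisable phloroglucinol.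
- The enabling feature is that ring C is attached to ring A through O1–C8a and C4–C4a, the two termini of an ortho-quinone methide of a phloroglucinol. C2 is benzylic to ring B with O4' para to C1', so C2–C3 maps onto the vinyl group of an electron-rich para-alkoxystyrene and ring C onto a hetero-[4+2] union of the two halves.

## Retrosynthesis

**19 to 18 to 17 (end game, no skeletal bond cut).** The target 19 is taken back to its tetrakis-silyl ether 18 and then to the 4-methoxyflavan 17, trading the C4 carbonyl for C4–H/C4–OMe. A flavan cannot open to a chalcone, so C2 stays fixed until the ketone appears, and after that only acidic fluoride is used. The methoxy group makes C4–H the most hydridic C–H bond in 17, so one equivalent of DDQ should reach the ketone. Silyl ethers are chosen because benzyl ethers would need hydrogenolysis and acetal-type groups strong acid, both unsafe for the prenyl group next to O3'. The forward steps must oxidise C4 without touching the prenyl CH2 or C2–H, and desilylate without forming a phenoxide.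

**17 to 15 plus 12 (key cut: C3–C4 and O1–C2).** Ring C is opened to the salicylaldehyde dimethyl acetal 15, which serves as precursor of the 4-methoxy ortho-quinone methide 16, and the B/D-ring styrene 12. The neighbouring classical cut (C2–C3 by aldol, O1–C2 by oxa-Michael through a chalcone) forms C2 reversibly under base and offers no handle for its configuration. The chosen cut forms two bonds and the ring in one convergent, kinetically controlled step under acid, and delivers C4 already oxygenated. The precursors are of comparable size; 15 is two steps from a commercial aldehyde. The forward reaction must accept a hindered, highly stabilised oxocarbenium ion, choose the styrene over the prenyl alkene, and set C2 by catalyst control.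

**15 to 14 to 13.** The acetal comes from aldehyde 14, and 14 from 2,4,6-trihydroxybenzaldehyde 13 by silylating two of the three hydroxyls. The third is the one needed as O1 and is the least reactive, because it is hydrogen-bonded to the aldehyde. Triisopropylsilyl groups are chosen because they survive acid and shield C6 and C8 of ring A against Friedel–Crafts self-condensation.

**12 to 11 to 10.** The vinyl group is cut at its C=C bond back to aldehyde 11 (Wittig methylenation), and both silyl ethers back to the phenol–alcohol 10. A vinyl group is installed last because a styrene would not survive the thermal and oxidative steps that precede it.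

**10 to 9 (C2'–prenyl bond).** The prenyl group is traced to the 1,1-dimethylallyl ether on O3' in 9. A [3,3] shift can only go to C2', since the other ortho position carries O4'. Direct C-prenylation of a phenoxide or cross-coupling at this doubly flanked position would be less selective and would need a halide that has no other use.

**9 to 8 to 7 to 6 (C3'' stereocentre).** The aldehyde and the C4'' methylene of 9 come from diol 8 (benzylic oxidation), and 8 from epoxy ester 7 by one hydride reagent that reduces the ester and opens the epoxide at the benzylic carbon. Epoxide 7 comes from chromene 6 by Jacobsen epoxidation, for which 2,2-dimethylchromenes with an electron-poor arene are ideal substrates. The oxygen at C3'' is placed before the prenyl group exists; the only other alkene in 6 is a monosubstituted vinyl group, a poor substrate for the manganese catalyst.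

**6 to 5 to 4 plus 2.** The tertiary allyl ether is the semihydrogenation product of propargyl ether 5, made from phenol 4 and 3-chloro-3-methylbut-1-yne 2.

**4 to 3 to 1 plus 2 (ring D: C5'–C4'' and O4'–C2'').** Chromene 4 is opened to aryl propargyl ether 3. Its Claisen rearrangement can only reach C5', and the resulting allene closes onto O4'. Ether 3 comes from methyl 3,4-dihydroxybenzoate 1 and 2 by alkylation of the more acidic 4-OH. Reagent 2 thus supplies both five-carbon units, and the ester carbon of 1 becomes the styrene α-carbon, later C2.

## Roads not taken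

Alternative 1: ring D by a propargyl ether Claisen cascade as the strategic step.
- Cut and key step: the aryl propargyl ether A1 (5-bromo-2-(2-methylbut-3-yn-2-yloxy)benzaldehyde) is heated; a [3,3] shift forms C5'–C4'' and electrocyclisation re-forms O4'–C2'', giving chromene A2.
- Merits: purely thermal, regiochemistry forced, fully known chemistry. The bromide at C1' would reach a vinyl group by a single cross-coupling, one operation shorter than the ester reduction, oxidation and methylenation used here.
- Weak points: it creates neither stereocentre and leaves the joining of ring B to ring A open. The aldehyde must be converted into O3' by a peroxide-based Dakin oxidation next to the chromene alkene. The bromide must survive semihydrogenation and hydride steps.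
- Comparison: the same cascade is used in the chosen plan as step 2, on an ester that already carries O3'. Against the shorter vinylation and the fully known chemistry of this road, the chosen plan sets that its defining step is the one that joins the halves and creates C2.

Alternative 2: ring D from a ring B quinone methide and an alkenylboronate.
- Cut and key step: the ortho-quinone methide from hydroxymethyl phenol A3 adds 2-methylprop-1-enylboronic acid pinacol ester A4 under a chiral phosphoric acid. C4''–C3'' and O4'–C2'' form, giving boronate A5, whose C–B bond would be oxidised with retention to the (3''S) carbinol.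
- Merits: ring D and C3'' arise in one step, about two steps shorter than chromene formation, epoxidation and reductive opening.
- Weak points: an alkenylboronate is a weak π-nucleophile, the unstabilised quinone methide of a bromophenol is hard to generate with a weak acid, and enantiocontrol at a boron-bearing carbon in such a cycloaddition is without precedent. The stereocentre it addresses is the one that Jacobsen epoxidation of a 2,2-dimethylchromene already sets reliably.
- Comparison: this road is shorter for ring D, but it spends its one unprecedented step on the easier stereocentre and leaves C2 unsolved. The chosen plan uses reliable chemistry for C3'' and places its new step at C2, where the classical chalcone cyclisation offers no control.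

Alternative 3: ring A closed last through an acylketene.
- Cut and key step: C4a–C5 is cut. Thermolysis of dioxinone A6 releases an acylketene that is attacked by the pyranone carbon destined to be C4a; enolisation aromatises ring A and gives flavanone A7.
- Merits: ring A appears with both hydroxyls free, so no ring A protection and no C4 oxidation are needed. C2 would be set earlier on a dihydropyranone by established asymmetric hetero-Diels–Alder chemistry, which is safer stereocontrol at C2 than the chosen plan can claim.
- Weak points: the whole polyketide chain is built linearly on the valuable ring B aldehyde. The 2-aryl-dihydropyranone with its para-oxygenated aryl group can open by retro-oxa-Michael reaction at thermolysis temperature and erode C2. Acylketenes prefer oxygen nucleophiles, so C-acylation is not assured. The methoxymethyl ether in A7 needs acid for removal next to the prenyl group.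
- Comparison: against the better-founded C2 control of this road, the chosen plan sets convergence (ring A in two steps), a shorter longest sequence, and a fluoride-only end game.

Key step: step 13

Assumption: the sense of induction of the chiral acid in step 13 cannot be derived from a closely related case; the route is written for the catalyst enantiomer with which the (2S) series is found to prevail.

Assumption: 17 is drawn as the 2,4-cis isomer expected from an endo approach; its C4 epimer, if formed, converges on the same ketone 18.

## Route

Chroman numbering is used for the B/D-ring building blocks: chroman C6 = C1', C7 = C2', C8 = C3', C3 = C3''.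

Step 1
Reactants: 1 methyl 3,4-dihydroxybenzoate; 2 3-chloro-3-methylbut-1-yne
Product: 3 methyl 3-hydroxy-4-(2-methylbut-3-yn-2-yloxy)benzoate
Conditions: K2CO3 (1.1 equiv), KI (cat.), DMF, 65 °C, Ar
Reagents that add atoms: none
Why: Williamson-type O-alkylation with a tertiary propargylic chloride; the 4-OH, para to the ester, is the more acidic hydroxyl and its phenoxide should be alkylated selectively with about one equivalent of base.

Step 2
Reactants: 3 methyl 3-hydroxy-4-(2-methylbut-3-yn-2-yloxy)benzoate
Product: 4 methyl 8-hydroxy-2,2-dimethyl-2H-chromene-6-carboxylate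
Conditions: N,N-diethylaniline, 185 °C, Ar
Reagents that add atoms: none
Why: Aromatic propargyl Claisen rearrangement to C5, the only free ortho position, followed by 1,5-hydrogen shift and oxa-6π electrocyclisation should give the 2,2-dimethylchromene; no stereocentre is formed.

Step 3
Reactants: 4 methyl 8-hydroxy-2,2-dimethyl-2H-chromene-6-carboxylate; 2 3-chloro-3-methylbut-1-yne
Product: 5 methyl 2,2-dimethyl-8-(2-methylbut-3-yn-2-yloxy)-2H-chromene-6-carboxylate
Conditions: 2 (1.5 equiv), DBU, CuCl2 (1 mol %), MeCN, 0 °C → rt
Reagents that add atoms: none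
Why: Copper-catalysed O-propargylation of the remaining phenol; the low temperature keeps the new propargyl ether from rearranging.

Step 4
Reactants: 5 methyl 2,2-dimethyl-8-(2-methylbut-3-yn-2-yloxy)-2H-chromene-6-carboxylate
Product: 6 methyl 2,2-dimethyl-8-(2-methylbut-3-en-2-yloxy)-2H-chromene-6-carboxylate
Conditions: H2 (1 atm), Lindlar catalyst (Pd/CaCO3 poisoned with Pb(OAc)2), quinoline, EtOAc, rt
Reagents that add atoms: none
Why: Lindlar semihydrogenation of the terminal alkyne; the conjugated chromene alkene and the ester are not reduced on poisoned palladium, and hydrogen uptake is followed to stop at the alkene.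

Step 5
Reactants: 6 methyl 2,2-dimethyl-8-(2-methylbut-3-en-2-yloxy)-2H-chromene-6-carboxylate
Product: 7 methyl (3S,4S)-3,4-epoxy-2,2-dimethyl-8-(2-methylbut-3-en-2-yloxy)chroman-6-carboxylate
Conditions: (S,S)-(salen)MnCl [(S,S)-N,N'-bis(3,5-di-tert-butylsalicylidene)-1,2-cyclohexanediaminomanganese chloride] (4 mol %), aq. NaOCl buffered to pH 11.3, 4-phenylpyridine N-oxide (cat.), CH2Cl2, 0 °C
Reagents that add atoms: sodium hypochlorite, [Na+].[O-]Cl
Why: Jacobsen epoxidation of a cis-disubstituted, aryl-conjugated alkene in a 2,2-dimethylchromene with an electron-poor arene, the best substrate class for this catalyst; the (S,S)-catalyst delivers oxygen to the face that gives the (3S,4S)-epoxide, and the monosubstituted vinyl group is a poor substrate.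

Step 6
Reactants: 7 methyl (3S,4S)-3,4-epoxy-2,2-dimethyl-8-(2-methylbut-3-en-2-yloxy)chroman-6-carboxylate
Product: 8 (3S)-6-(hydroxymethyl)-2,2-dimethyl-8-(2-methylbut-3-en-2-yloxy)chroman-3-ol
Conditions: LiAlH4, THF, 0 °C → rt; aq. NaOH work-up
Reagents that add atoms: none
Why: Hydride reduction of the ester and regioselective epoxide opening at benzylic C4 (attack at C3 is blocked by the adjacent quaternary C2); the C3–O bond is untouched, so the (3S) centre is retained.

Step 7
Reactants: 8 (3S)-6-(hydroxymethyl)-2,2-dimethyl-8-(2-methylbut-3-en-2-yloxy)chroman-3-ol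
Product: 9 (3S)-3-hydroxy-2,2-dimethyl-8-(2-methylbut-3-en-2-yloxy)chroman-6-carbaldehyde
Conditions: MnO2 (activated, excess), CH2Cl2, rt
Reagents that add atoms: none
Why: MnO2 oxidises benzylic alcohols selectively; the unactivated secondary alcohol should stay.

Step 8
Reactants: 9 (3S)-3-hydroxy-2,2-dimethyl-8-(2-methylbut-3-en-2-yloxy)chroman-6-carbaldehyde
Product: 10 (3S)-3,8-dihydroxy-2,2-dimethyl-7-(3-methylbut-2-enyl)chroman-6-carbaldehyde
Conditions: N,N-diethylaniline, 130 °C, Ar
Reagents that add atoms: none
Why: Aromatic Claisen rearrangement of a 1,1-dimethylallyl aryl ether; the [3,3] shift to C7, the only open ortho position and the one next to the electron-withdrawing aldehyde, gives the linear prenyl group after rearomatisation, and the basic medium suppresses cyclisation of the ortho-prenyl phenol.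

Step 9
Reactants: 10 (3S)-3,8-dihydroxy-2,2-dimethyl-7-(3-methylbut-2-enyl)chroman-6-carbaldehyde
Product: 11 (3S)-3,8-bis(tert-butyldimethylsilyloxy)-2,2-dimethyl-7-(3-methylbut-2-enyl)chroman-6-carbaldehyde
Conditions: TBSOTf (2.5 equiv), 2,6-lutidine, CH2Cl2, −78 → 0 °C
Reagents that add atoms: tert-butyldimethylsilyl trifluoromethanesulfonate, CC(C)(C)[Si](C)(C)OS(=O)(=O)C(F)(F)F
Why: Silyl triflate with a hindered base silylates both the flanked phenol and the neopentyl-type secondary alcohol in one operation; excess lutidine keeps the medium non-acidic for the prenyl group and the aldehyde.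

Step 10
Reactants: 11 (3S)-3,8-bis(tert-butyldimethylsilyloxy)-2,2-dimethyl-7-(3-methylbut-2-enyl)chroman-6-carbaldehyde
Product: 12 (3S)-3,8-bis(tert-butyldimethylsilyloxy)-2,2-dimethyl-7-(3-methylbut-2-enyl)-6-vinylchroman
Conditions: Ph3PCH3Br, KOtBu, THF, 0 °C → rt
Reagents that add atoms: methyltriphenylphosphonium bromide, C[P+](c1ccccc1)(c1ccccc1)c1ccccc1.[Br-]
Why: Wittig methylenation of an aryl aldehyde; the preformed ylide leaves the aryl silyl ether intact.

Step 11
Reactants: 13 2,4,6-trihydroxybenzaldehyde
Product: 14 2-hydroxy-4,6-bis(triisopropylsilyloxy)benzaldehyde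
Conditions: TIPSCl (2.1 equiv), imidazole, DMF, 0 °C → rt
Reagents that add atoms: triisopropylsilyl chloride, CC(C)[Si](Cl)(C(C)C)C(C)C
Why: Silyl ether formation at the para hydroxyl and at one of the two equivalent ortho hydroxyls; the last hydroxyl is deactivated by its hydrogen bond to the aldehyde, so the reaction should stop at the bis-ether.

Step 12
Reactants: 14 2-hydroxy-4,6-bis(triisopropylsilyloxy)benzaldehyde
Product: 15 2-(dimethoxymethyl)-3,5-bis(triisopropylsilyloxy)phenol
Conditions: HC(OMe)3, MeOH, pyridinium p-toluenesulfonate (cat.), rt; Et3N quench; used without chromatography on silica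
Reagents that add atoms: trimethyl orthoformate, COC(OC)OC; methanol, CO
Why: Acid-catalysed acetalisation with the orthoformate as dehydrating agent; the acid is neutralised before concentration because this electron-rich ortho-hydroxy acetal ionises easily.

Step 13
Reactants: 15 2-(dimethoxymethyl)-3,5-bis(triisopropylsilyloxy)phenol; 12 (3S)-3,8-bis(tert-butyldimethylsilyloxy)-2,2-dimethyl-7-(3-methylbut-2-enyl)-6-vinylchroman
Product: 17 (2S,4S)-2-[(3S)-3,8-bis(tert-butyldimethylsilyloxy)-2,2-dimethyl-7-(3-methylbut-2-enyl)chroman-6-yl]-4-methoxy-5,7-bis(triisopropylsilyloxy)chroman, via 4-methoxy ortho-quinone methide 16 (not isolated)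
Conditions: 3,3'-bis(2,4,6-triisopropylphenyl)-1,1'-binaphthalene-2,2'-diyl N-(trifluoromethanesulfonyl)phosphoramide (10 mol %, whichever enantiomer leads to the (2S)-flavan), 5 Å molecular sieves, PhMe, −40 °C; 15 (1.5 equiv) added slowly
Reagents that add atoms: none
Why: Proposed new method: the acid protonates an acetal oxygen of 15 and methanol leaves (taken up by the sieves), giving 16 in its O-protonated form, an oxocarbenium ion held to the chiral phosphoramidate through the phenol hydrogen bond. The CH2 terminus of styrene 12 attacks C4, and the developing benzylic cation at C2, stabilised by O4' para to C1', is captured by the phenolic oxygen in an asynchronous inverse-electron-demand hetero-[4+2] cycloaddition that forms C3–C4 and O1–C2. The closest known reaction types are the achiral acid-promoted [4+2] of salicylaldehyde acetals with styrenes to cis-4-alkoxy-2-arylchromans and the chiral N-triflylphosphoramide-catalysed [4+2] of 4-aryl ortho-quinone methides with styrenes; new here is enantiocontrol for an intermolecular 4-alkoxy ortho-quinone methide. Ring C closes as a six-membered ring by cycloaddition (in the stepwise limit, 6-endo capture of the C2 cation by O1). C2 is set by the catalyst: the ion pair sits in the pocket between the 3,3'-aryl groups, so one face of the styrene is presented to C4, and the remote (3''S) centre is not expected to bias the outcome. C4 follows from the endo approach (2,4-cis) and is not needed later. The step needs chemoselectivity for the styrene over the prenyl alkene, over C6' and over ring A of a second molecule of 15, as well as stability of the product: the para-alkoxystyrene is the strongest π-nucleophile present, the polarity of both partners fixes the orientation, the triisopropylsilyl groups shield C6 and C8, slow addition keeps 16 dilute, and the acetal ionises more easily than the monoether 17.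

Step 14
Reactants: 17 (2S,4S)-2-[(3S)-3,8-bis(tert-butyldimethylsilyloxy)-2,2-dimethyl-7-(3-methylbut-2-enyl)chroman-6-yl]-4-methoxy-5,7-bis(triisopropylsilyloxy)chroman
Product: 18 (2S)-2-[(3S)-3,8-bis(tert-butyldimethylsilyloxy)-2,2-dimethyl-7-(3-methylbut-2-enyl)chroman-6-yl]-5,7-bis(triisopropylsilyloxy)chroman-4-one
Conditions: DDQ (1.2 equiv), CH2Cl2/H2O (20:1), 0 °C
Reagents that add atoms: water, O
Why: DDQ oxidation of a benzylic methyl ether: hydride is abstracted from C4–H, the most hydridic C–H bond (benzylic, α to OMe, ortho/para to three ring oxygens), and water converts the cation into the ketone with loss of methanol; C2 is not involved, and low temperature with a small excess should spare the prenyl CH2.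

Step 15
Reactants: 18 (2S)-2-[(3S)-3,8-bis(tert-butyldimethylsilyloxy)-2,2-dimethyl-7-(3-methylbut-2-enyl)chroman-6-yl]-5,7-bis(triisopropylsilyloxy)chroman-4-one
Product: 19 (2S)-5,7-dihydroxy-2-[(3S)-3,8-dihydroxy-2,2-dimethyl-7-(3-methylbut-2-enyl)chroman-6-yl]chroman-4-one (target)
Conditions: HF·pyridine (excess), pyridine, THF, 0 °C → rt
Reagents that add atoms: none
Why: Fluoride-mediated desilylation under buffered acidic conditions; no phenoxide is formed, so the flavanone should not open to the chalcone and C2 is kept, while the medium is too weakly acidic to cyclise the prenyl group onto O3'.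

## Compound list

1 | methyl 3,4-dihydroxybenzoate | COC(=O)c1ccc(O)c(O)c1 | starting material
2 | 3-chloro-3-methylbut-1-yne | C#CC(C)(C)Cl | starting material
3 | methyl 3-hydroxy-4-(2-methylbut-3-yn-2-yloxy)benzoate | COC(=O)c1ccc(OC(C)(C)C#C)c(O)c1 | intermediate
4 | methyl 8-hydroxy-2,2-dimethyl-2H-chromene-6-carboxylate | COC(=O)c1cc(O)c2OC(C)(C)C=Cc2c1 | intermediate
5 | methyl 2,2-dimethyl-8-(2-methylbut-3-yn-2-yloxy)-2H-chromene-6-carboxylate | COC(=O)c1cc(OC(C)(C)C#C)c2OC(C)(C)C=Cc2c1 | intermediate
6 | methyl 2,2-dimethyl-8-(2-methylbut-3-en-2-yloxy)-2H-chromene-6-carboxylate | COC(=O)c1cc(OC(C)(C)C=C)c2OC(C)(C)C=Cc2c1 | intermediate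
7 | methyl (3S,4S)-3,4-epoxy-2,2-dimethyl-8-(2-methylbut-3-en-2-yloxy)chroman-6-carboxylate | COC(=O)c1cc(OC(C)(C)C=C)c2OC(C)(C)[C@H]3O[C@H]3c2c1 | intermediate
8 | (3S)-6-(hydroxymethyl)-2,2-dimethyl-8-(2-methylbut-3-en-2-yloxy)chroman-3-ol | OCc1cc(OC(C)(C)C=C)c2OC(C)(C)[C@@H](O)Cc2c1 | intermediate
9 | (3S)-3-hydroxy-2,2-dimethyl-8-(2-methylbut-3-en-2-yloxy)chroman-6-carbaldehyde | O=Cc1cc(OC(C)(C)C=C)c2OC(C)(C)[C@@H](O)Cc2c1 | intermediate
10 | (3S)-3,8-dihydroxy-2,2-dimethyl-7-(3-methylbut-2-enyl)chroman-6-carbaldehyde | O=Cc1cc2C[C@H](O)C(C)(C)Oc2c(O)c1CC=C(C)C | intermediate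
11 | (3S)-3,8-bis(tert-butyldimethylsilyloxy)-2,2-dimethyl-7-(3-methylbut-2-enyl)chroman-6-carbaldehyde | O=Cc1cc2C[C@H](O[Si](C)(C)C(C)(C)C)C(C)(C)Oc2c(O[Si](C)(C)C(C)(C)C)c1CC=C(C)C | intermediate
12 | (3S)-3,8-bis(tert-butyldimethylsilyloxy)-2,2-dimethyl-7-(3-methylbut-2-enyl)-6-vinylchroman | C=Cc1cc2C[C@H](O[Si](C)(C)C(C)(C)C)C(C)(C)Oc2c(O[Si](C)(C)C(C)(C)C)c1CC=C(C)C | intermediate
13 | 2,4,6-trihydroxybenzaldehyde | O=Cc1c(O)cc(O)cc1O | starting material
14 | 2-hydroxy-4,6-bis(triisopropylsilyloxy)benzaldehyde | O=Cc1c(O)cc(O[Si](C(C)C)(C(C)C)C(C)C)cc1O[Si](C(C)C)(C(C)C)C(C)C | intermediate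
15 | 2-(dimethoxymethyl)-3,5-bis(triisopropylsilyloxy)phenol | COC(OC)c1c(O)cc(O[Si](C(C)C)(C(C)C)C(C)C)cc1O[Si](C(C)C)(C(C)C)C(C)C | intermediate
16 | 6-(methoxymethylidene)-3,5-bis(triisopropylsilyloxy)cyclohexa-2,4-dien-1-one (4-methoxy ortho-quinone methide, formed in the flask) | COC=C1C(=O)C=C(O[Si](C(C)C)(C(C)C)C(C)C)C=C1O[Si](C(C)C)(C(C)C)C(C)C | intermediate
17 | (2S,4S)-2-[(3S)-3,8-bis(tert-butyldimethylsilyloxy)-2,2-dimethyl-7-(3-methylbut-2-enyl)chroman-6-yl]-4-methoxy-5,7-bis(triisopropylsilyloxy)chroman | CO[C@H]1C[C@@H](c2cc3C[C@H](O[Si](C)(C)C(C)(C)C)C(C)(C)Oc3c(O[Si](C)(C)C(C)(C)C)c2CC=C(C)C)Oc2cc(O[Si](C(C)C)(C(C)C)C(C)C)cc(O[Si](C(C)C)(C(C)C)C(C)C)c12 | intermediate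
18 | (2S)-2-[(3S)-3,8-bis(tert-butyldimethylsilyloxy)-2,2-dimethyl-7-(3-methylbut-2-enyl)chroman-6-yl]-5,7-bis(triisopropylsilyloxy)chroman-4-one | O=C1C[C@@H](c2cc3C[C@H](O[Si](C)(C)C(C)(C)C)C(C)(C)Oc3c(O[Si](C)(C)C(C)(C)C)c2CC=C(C)C)Oc2cc(O[Si](C(C)C)(C(C)C)C(C)C)cc(O[Si](C(C)C)(C(C)C)C(C)C)c12 | intermediate
19 | (2S)-5,7-dihydroxy-2-[(3S)-3,8-dihydroxy-2,2-dimethyl-7-(3-methylbut-2-enyl)chroman-6-yl]chroman-4-one | CC(C)=CCc1c([C@@H]2CC(=O)c3c(O)cc(O)cc3O2)cc2c(c1O)OC(C)(C)[C@@H](O)C2 | target

## Step count and uncertain steps

Total: 15 steps. Longest linear sequence: 13 steps (steps 1–10 from 1 to styrene 12, then steps 13–15); the ring A branch is 2 steps (11 and 12).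

**Step 13 (key step, new method).**
- What may go wrong: poor facial selectivity at C2, because the styrene offers no hydrogen-bond handle to the catalyst; slow reaction of the highly stabilised and hindered cation; Friedel–Crafts self-condensation of ring A or premature ionisation of 15 on isolation; re-ionisation of the product at C4.
- Fallback (known chemistry): 12 and 15 (15 made in the flask from 14 and trimethyl orthoformate if it does not survive isolation) would be combined with an achiral acid such as Sc(OTf)3 in CH2Cl2. This cis-selective [4+2] should give 17 together with its (2R,4R) diastereomer F1. DDQ oxidation of the mixture as in step 14 would give 18 and the (2R) ketone F2. These are diastereomers because of the fixed (3''S) centre, so they would be separated by chromatography or preparative HPLC; F2 could in principle be re-equilibrated by an amine base through reversible retro-oxa-Michael opening and recycled. The fallback sets out from 12 and 15 and returns at 18.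

**Step 14 (DDQ oxidation).**
- What may go wrong: competing hydride abstraction at the doubly activated prenyl CH2 or at C2–H, or over-oxidation towards the flavone level, since both aromatic rings are electron-rich.
- Fallback: from 17, solvolysis of the C4 methyl ether in wet THF with pyridinium p-toluenesulfonate would give the (2S)-flavan-4-ol F3 (both C4 epimers). Dess–Martin periodinane buffered with NaHCO3 would then oxidise the alcohol to 18, avoiding any C–H abstraction. Returns at 18.

**Step 8 (Claisen rearrangement).**
- What may go wrong: loss of the tertiary allyl group by fragmentation, or migration by the para pathway to C5, because the target position is flanked by the aldehyde.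
- Fallback: from 4, O-allylation with allyl bromide and K2CO3 would give allyl ether F4. Jacobsen epoxidation as in step 5 would give epoxide F5, LiAlH4 as in step 6 diol F6, and MnO2 as in step 7 aldehyde F7. The Claisen rearrangement of this simple allyl ether at 190 °C is robust and would give the 7-allyl phenol F8. Cross-metathesis with 2-methylbut-2-ene and the second-generation Grubbs catalyst (H2IMes)(PCy3)Cl2Ru=CHPh would convert allyl into prenyl and return at 10.

**Step 15 (global desilylation).**
- What may go wrong: incomplete cleavage of the hindered aryl silyl ether on ring B under acidic fluoride; forcing with more basic fluoride risks epimerisation at C2 through ring opening.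
- Fallback: a two-stage unmasking from 18. Bu4NF buffered with acetic acid (THF, 0 °C) would remove the three aryl silyl ethers and give the ring D mono-silyl ether F9. Aqueous HF in MeCN would then cleave the remaining alkyl silyl ether and return at 19.

**Step 6 (double reduction).**
- What may go wrong: incomplete epoxide opening at temperatures the allyl ether tolerates, or partial hydride attack at C3.
- Fallback: from 7, radical epoxide opening with Cp2TiCl (trivalent titanium, made from Cp2TiCl2 and Zn) and 1,4-cyclohexadiene in THF. Cleavage of the benzylic C4–O bond to the more stable radical should give hydroxy ester F10, and i-Bu2AlH (CH2Cl2, −78 °C) would reduce it to 8. Returns at 8.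

## Further compounds

F1 | step 13 | (2R,4R)-2-[(3S)-3,8-bis(tert-butyldimethylsilyloxy)-2,2-dimethyl-7-(3-methylbut-2-enyl)chroman-6-yl]-4-methoxy-5,7-bis(triisopropylsilyloxy)chroman | CO[C@@H]1C[C@H](c2cc3C[C@H](O[Si](C)(C)C(C)(C)C)C(C)(C)Oc3c(O[Si](C)(C)C(C)(C)C)c2CC=C(C)C)Oc2cc(O[Si](C(C)C)(C(C)C)C(C)C)cc(O[Si](C(C)C)(C(C)C)C(C)C)c12
F2 | step 13 | (2R)-2-[(3S)-3,8-bis(tert-butyldimethylsilyloxy)-2,2-dimethyl-7-(3-methylbut-2-enyl)chroman-6-yl]-5,7-bis(triisopropylsilyloxy)chroman-4-one | O=C1C[C@H](c2cc3C[C@H](O[Si](C)(C)C(C)(C)C)C(C)(C)Oc3c(O[Si](C)(C)C(C)(C)C)c2CC=C(C)C)Oc2cc(O[Si](C(C)C)(C(C)C)C(C)C)cc(O[Si](C(C)C)(C(C)C)C(C)C)c12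
F3 | step 14 | (2S)-2-[(3S)-3,8-bis(tert-butyldimethylsilyloxy)-2,2-dimethyl-7-(3-methylbut-2-enyl)chroman-6-yl]-5,7-bis(triisopropylsilyloxy)chroman-4-ol, both C4 epimers | OC1C[C@@H](c2cc3C[C@H](O[Si](C)(C)C(C)(C)C)C(C)(C)Oc3c(O[Si](C)(C)C(C)(C)C)c2CC=C(C)C)Oc2cc(O[Si](C(C)C)(C(C)C)C(C)C)cc(O[Si](C(C)C)(C(C)C)C(C)C)c12
F4 | step 8 | methyl 8-(allyloxy)-2,2-dimethyl-2H-chromene-6-carboxylate | COC(=O)c1cc(OCC=C)c2OC(C)(C)C=Cc2c1
F5 | step 8 | methyl (3S,4S)-8-(allyloxy)-3,4-epoxy-2,2-dimethylchroman-6-carboxylate | COC(=O)c1cc(OCC=C)c2OC(C)(C)[C@H]3O[C@H]3c2c1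
F6 | step 8 | (3S)-8-(allyloxy)-6-(hydroxymethyl)-2,2-dimethylchroman-3-ol | OCc1cc(OCC=C)c2OC(C)(C)[C@@H](O)Cc2c1
F7 | step 8 | (3S)-8-(allyloxy)-3-hydroxy-2,2-dimethylchroman-6-carbaldehyde | O=Cc1cc(OCC=C)c2OC(C)(C)[C@@H](O)Cc2c1
F8 | step 8 | (3S)-7-allyl-3,8-dihydroxy-2,2-dimethylchroman-6-carbaldehyde | O=Cc1cc2C[C@H](O)C(C)(C)Oc2c(O)c1CC=C
F9 | step 15 | (2S)-2-[(3S)-3-(tert-butyldimethylsilyloxy)-8-hydroxy-2,2-dimethyl-7-(3-methylbut-2-enyl)chroman-6-yl]-5,7-dihydroxychroman-4-one | CC(C)=CCc1c([C@@H]2CC(=O)c3c(O)cc(O)cc3O2)cc2c(c1O)OC(C)(C)[C@@H](O[Si](C)(C)C(C)(C)C)C2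
F10 | step 6 | methyl (3S)-3-hydroxy-2,2-dimethyl-8-(2-methylbut-3-en-2-yloxy)chroman-6-carboxylate | COC(=O)c1cc(OC(C)(C)C=C)c2OC(C)(C)[C@@H](O)Cc2c1
A1 | alternative 1 | 5-bromo-2-(2-methylbut-3-yn-2-yloxy)benzaldehyde | O=Cc1cc(Br)ccc1OC(C)(C)C#C
A2 | alternative 1 | 6-bromo-2,2-dimethyl-2H-chromene-8-carbaldehyde | O=Cc1cc(Br)cc2C=CC(C)(C)Oc12
A3 | alternative 2 | 4-bromo-2-(hydroxymethyl)-6-(methoxymethoxy)phenol | COCOc1cc(Br)cc(CO)c1O
A4 | alternative 2 | 2-methylprop-1-enylboronic acid pinacol ester | CC(C)=CB1OC(C)(C)C(C)(C)O1
A5 | alternative 2 | 6-bromo-8-(methoxymethoxy)-2,2-dimethylchroman-3-yl boronic acid pinacol ester, configuration giving the (3S) carbinol on oxidation | COCOc1cc(Br)cc2C[C@H](B3OC(C)(C)C(C)(C)O3)C(C)(C)Oc12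
A6 | alternative 3 | 6-{[(2S)-2-[(3S)-3-(tert-butyldimethylsilyloxy)-8-(methoxymethoxy)-2,2-dimethyl-7-(3-methylbut-2-enyl)chroman-6-yl]-4-oxo-3,4-dihydro-2H-pyran-6-yl]methyl}-2,2-dimethyl-4H-1,3-dioxin-4-one | CC1(C)OC(CC2=CC(=O)C[C@@H](c3cc4C[C@H](O[Si](C)(C)C(C)(C)C)C(C)(C)Oc4c(OCOC)c3CC=C(C)C)O2)=CC(=O)O1
A7 | alternative 3 | (2S)-2-[(3S)-3-(tert-butyldimethylsilyloxy)-8-(methoxymethoxy)-2,2-dimethyl-7-(3-methylbut-2-enyl)chroman-6-yl]-5,7-dihydroxychroman-4-one | O=C1C[C@@H](c2cc3C[C@H](O[Si](C)(C)C(C)(C)C)C(C)(C)Oc3c(OCOC)c2CC=C(C)C)Oc2cc(O)cc(O)c12
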